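The target is cut through ring B at C7–C8 and C11–C12 (C1 exocyclic CH2, ring A C2–C7, ring B C7–C12): C8–C11 is a butan-2-one unit bridging the spiro carbon C7 and C12. One Michael–aldol operation between methyl vinyl ketone and a ring A 2-formyl ketone therefore closes ring B as a spiro cyclohexenone and sets the quaternary stereocentre C7, the face being chosen by the C5 bromide acting across the gem-dimethyl carbon C6. The precursor is (2Z,4R)-4-bromo-2-(hydroxymethylidene)-3,3-dimethylcyclohexanone, whose bromide is set by a stereospecific bromonium cyclisation. The enone left at C10–C12 then takes on the C11 bromide, the C10 methyl and chloride, and the C2 ketone becomes the methylene.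

Key step: step 7

Remark: positions in the Why lines use the numbers C1–C12 defined above; centres that are destroyed again later (the ester-bearing carbon of 8, the two new centres of 9, the carbinol carbon of 13) are carried as mixtures and written without descriptors.

Step 1
Reactants: 1 3-methylbut-2-en-1-ol
Product: 2 (2R)-2-bromo-3-chloro-3-methylbutan-1-ol
Conditions: NBS, ClTi(OiPr)3, chiral tridentate Schiff base ligand (20 mol%, enantiomer giving 2R), hexanes, −20 °C
Reagents that add atoms: N-bromosuccinimide, O=C1CCC(=O)N1Br; chlorotitanium triisopropoxide, CC(C)O[Ti](Cl)(OC(C)C)OC(C)C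
Why: Catalytic enantioselective bromochlorination of an allylic alcohol, in which the titanium-bound alkoxide and the chiral ligand direct bromonium formation to one alkene face and titanium-bound chloride opens it anti at the tertiary carbon, sets the C–Br centre (2R) that later becomes C5.

Step 2
Reactants: 2 (2R)-2-bromo-3-chloro-3-methylbutan-1-ol
Product: 3 (2R)-2-bromo-3-chloro-3-methylbutyl trifluoromethanesulfonate
Conditions: Tf2O, 2,6-lutidine, CH2Cl2, −78 °C
Reagents that add atoms: trifluoromethanesulfonic anhydride, O=S(=O)(OS(=O)(=O)C(F)(F)F)C(F)(F)F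
Why: Sulfonylation of the primary alcohol at low temperature gives a leaving group reactive enough for carbon alkylation beside the hindered halide carbons and does not touch the stereocentre.

Step 3
Reactants: 3 (2R)-2-bromo-3-chloro-3-methylbutyl trifluoromethanesulfonate; 4 methyl acetoacetate
Product: 6 methyl (6R)-6-bromo-7-chloro-7-methyl-3-oxooctanoate, via acetoacetate dianion 5 (not isolated)
Conditions: 4, NaH, THF, 0 °C; n-BuLi, 0 °C; then 3, −78 °C; NH4Cl quench
Reagents that add atoms: none
Why: γ-Alkylation of an acetoacetate dianion, in which the terminal carbanion displaces the primary triflate by SN2 at −78 °C faster than it can act as a base toward the halides, joins C3 to C4 without involving the C–Br centre.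

Step 4
Reactants: 6 methyl (6R)-6-bromo-7-chloro-7-methyl-3-oxooctanoate
Product: 8 methyl (3R)-3-bromo-2,2-dimethyl-6-oxocyclohexane-1-carboxylate, via bromonium ion 7 (not isolated)
Conditions: (CF3)2CHOH, 23 °C
Reagents that add atoms: none
Why: Solvolytic bromonium cyclisation of a vicinal bromochloride, in which the ionising and poorly nucleophilic solvent lets the tertiary chloride leave with anti participation of bromine and the keto ester enol carbon (C7) captures the tertiary end (C6) of bromonium ion 7 in a 6-endo closure, forms ring A and carries the C–Br configuration over unchanged as C5 (R).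

Step 5
Reactants: 8 methyl (3R)-3-bromo-2,2-dimethyl-6-oxocyclohexane-1-carboxylate
Product: 9 (4R)-4-bromo-2-(hydroxymethyl)-3,3-dimethylcyclohexan-1-ol
Conditions: LiAlH4, THF, 0 °C
Reagents that add atoms: none
Why: Hydride reduction of the β-keto ester takes both carbonyl groups to carbinols while the neopentyl-type secondary bromide resists hydride displacement at 0 °C, and the new centres need no control because step 6 removes them.

Step 6
Reactants: 9 (4R)-4-bromo-2-(hydroxymethyl)-3,3-dimethylcyclohexan-1-ol
Product: 10 (2Z,4R)-4-bromo-2-(hydroxymethylidene)-3,3-dimethylcyclohexan-1-one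
Conditions: IBX, DMSO, 23 °C
Reagents that add atoms: none
Why: IBX oxidation takes the primary and the secondary carbinol to the β-keto aldehyde, which rests as the chelated Z enol, and it is chosen because it neither chlorinates nor cleaves the 1,3-dicarbonyl unit.

Step 7
Reactants: 10 (2Z,4R)-4-bromo-2-(hydroxymethylidene)-3,3-dimethylcyclohexan-1-one; 11 methyl vinyl ketone
Product: 14 (4R,6R)-4-bromo-5,5-dimethylspiro[5.5]undec-7-ene-1,9-dione, via Michael adduct 12 (not isolated), via aldol 13 (not isolated)
Conditions: 11, Et3N (cat.), THF, 23 °C; then pyrrolidine (cat.), AcOH (cat.), 50 °C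
Reagents that add atoms: none
Why: Triethylamine generates the hydrogen-bonded enol or enolate of 10, which adds through C7 to the terminal carbon of 11 (C7–C8) to give the 2-formyl-2-(3-oxobutyl) ketone 12; pyrrolidinium acetate then turns the side-chain methyl ketone into its enamine, whose C11 attacks the formyl carbon C12, and loss of water from aldol 13 leaves the C11=C12 enone. The closest known reaction type is the Robinson-type Michael–aldol spiroannulation of 2-formylcycloalkanones with methyl vinyl ketone. Ring B closes in a 6-(enolendo)-exo-trig aldol step, the enamine double bond C10=C11 lying inside the new ring and the aldehyde oxygen outside it. The only new stereocentre, C7, is controlled by the C5 bromide: with bromine equatorial in the ring A half-chair the pseudoaxial C6 methyl covers one face of the planar C7, so C8 enters on the other face, trans to bromine, and the formyl carbon C12 ends cis to it. The step needs carbon alkylation at the crowded C7 and condensation at the aldehyde instead of the C2 ketone; the first is secured by the soft conjugate acceptor, the second by the far higher electrophilicity of the formyl group next to the hindered C2 ketone, while the weakly basic amine medium suppresses deformylation and leaves the neopentyl-type C5 bromide untouched.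

Step 8
Reactants: 14 (4R,6R)-4-bromo-5,5-dimethylspiro[5.5]undec-7-ene-1,9-dione
Product: 15 (4R,6R)-4-bromo-5,5-dimethyl-9-[(triethylsilyl)oxy]spiro[5.5]undec-8-en-1-one
Conditions: RhCl(PPh3)3 (2 mol%), Et3SiH, THF, 50 °C
Reagents that add atoms: triethylsilane, CC[SiH](CC)CC
Why: Rhodium-catalysed 1,4-hydrosilylation of the enone delivers hydride to C12 and silicon to oxygen, which fixes the enol ether regiospecifically at C10=C11 while the shielded C2 ketone and the alkyl bromide stay intact.

Step 9
Reactants: 15 (4R,6R)-4-bromo-5,5-dimethyl-9-[(triethylsilyl)oxy]spiro[5.5]undec-8-en-1-one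
Product: 16 (4R,6R,8S)-4,8-dibromo-5,5-dimethylspiro[5.5]undecane-1,9-dione
Conditions: NBS, THF, −78 °C to 0 °C
Reagents that add atoms: N-bromosuccinimide, O=C1CCC(=O)N1Br
Why: Electrophilic α-bromination of a silyl enol ether places bromine on C11 only, and it enters on the ring B face opposite the axial C2 carbonyl (the face of C6) because the other face of C11 is 1,3-diaxial to C2, which gives the equatorial 11S bromide that is also the more stable epimer.

Step 10
Reactants: 16 (4R,6R,8S)-4,8-dibromo-5,5-dimethylspiro[5.5]undecane-1,9-dione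
Product: 17 (4R,6R,8S,9R)-4,8-dibromo-9-hydroxy-5,5,9-trimethylspiro[5.5]undecan-1-one
Conditions: MeMgCl, CeCl3, THF, −78 °C
Reagents that add atoms: methylmagnesium chloride, C[Mg]Cl
Why: Organocerium 1,2-addition is non-basic and so adds methyl to the α-bromo C10 ketone without enolisation or loss of bromide and in preference to the C2 ketone buried between the spiro and gem-dimethyl carbons, mainly along the equatorial trajectory to give the axial 10R carbinol, whose configuration is not critical because C10 becomes planar in step 11.

Step 11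
Reactants: 17 (4R,6R,8S,9R)-4,8-dibromo-9-hydroxy-5,5,9-trimethylspiro[5.5]undecan-1-one
Product: 19 (4R,6R,8S,9S)-4,8-dibromo-9-chloro-5,5,9-trimethylspiro[5.5]undecan-1-one, via bromonium chloride 18 (not isolated)
Conditions: HCl (gas), CH2Cl2, −20 °C to 0 °C
Reagents that add atoms: hydrogen chloride, Cl
Why: Substitution of a tertiary β-bromo carbinol by chloride with neighbouring-group participation, in which ionisation at C10 lets the C11 bromine bridge on its own face to bromonium ion 18 and chloride opens the bridge at the more substituted C10 from the opposite face, sets C10 (S) trans to bromine, while attack at C11 is disfavoured electronically and by the axial C2 carbonyl beneath it.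

Step 12
Reactants: 19 (4R,6R,8S,9S)-4,8-dibromo-9-chloro-5,5,9-trimethylspiro[5.5]undecan-1-one
Product: 20 (2R,6S,8S,9S)-2,8-dibromo-9-chloro-1,1,9-trimethyl-5-methylidenespiro[5.5]undecane
Conditions: Cp2TiMe2, toluene, 70 °C, dark
Reagents that add atoms: dimethyltitanocene, C[Ti](C)(C1C=CC=C1)C1C=CC=C1
Why: Petasis methylenation, in which thermally formed Cp2Ti=CH2 is non-basic, compact enough for the neopentyl C2 ketone and indifferent to alkyl halides, converts C=O into C=CH2 without touching any stereocentre.

Compound list
1 | 3-methylbut-2-en-1-ol (prenol) | CC(C)=CCO | starting material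
2 | (2R)-2-bromo-3-chloro-3-methylbutan-1-ol | OC[C@@H](Br)C(C)(C)Cl | intermediate
3 | (2R)-2-bromo-3-chloro-3-methylbutyl trifluoromethanesulfonate | FC(F)(F)S(=O)(=O)OC[C@@H](Br)C(C)(C)Cl | intermediate
4 | methyl acetoacetate | COC(=O)CC(C)=O | starting material
5 | acetoacetate dianion (sodium lithium salt of 4; not isolated) | COC(=O)[CH-]C(=O)[CH2-].[Na+].[Li+] | intermediate
6 | methyl (6R)-6-bromo-7-chloro-7-methyl-3-oxooctanoate | COC(=O)CC(=O)CC[C@@H](Br)C(C)(C)Cl | intermediate
7 | bromonium ion from 6 (chloride salt; not isolated) | COC(=O)CC(=O)CC[C@@H]1C(C)(C)[Br+]1.[Cl-] | intermediate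
8 | methyl (3R)-3-bromo-2,2-dimethyl-6-oxocyclohexane-1-carboxylate (C1 epimers and enol) | COC(=O)C1C(=O)CC[C@@H](Br)C1(C)C | intermediate
9 | (4R)-4-bromo-2-(hydroxymethyl)-3,3-dimethylcyclohexan-1-ol (C1 and C2 epimers) | OCC1C(O)CC[C@@H](Br)C1(C)C | intermediate
10 | (2Z,4R)-4-bromo-2-(hydroxymethylidene)-3,3-dimethylcyclohexan-1-one | O/C=C1\C(=O)CC[C@@H](Br)C1(C)C | intermediate
11 | methyl vinyl ketone (but-3-en-2-one) | CC(=O)C=C | starting material
12 | (1S,3R)-3-bromo-2,2-dimethyl-6-oxo-1-(3-oxobutyl)cyclohexane-1-carbaldehyde (Michael adduct; not isolated) | O=C1CC[C@@H](Br)C(C)(C)[C@]1(C=O)CCC(C)=O | intermediate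
13 | (4R,6S)-4-bromo-7-hydroxy-5,5-dimethylspiro[5.5]undecane-1,9-dione (aldol, C7 epimers; not isolated) | O=C1CC[C@@H](Br)C(C)(C)[C@]12CCC(=O)CC2O | intermediate
14 | (4R,6R)-4-bromo-5,5-dimethylspiro[5.5]undec-7-ene-1,9-dione | O=C1CC[C@@H](Br)C(C)(C)[C@]12CCC(=O)C=C2 | intermediate
15 | (4R,6R)-4-bromo-5,5-dimethyl-9-[(triethylsilyl)oxy]spiro[5.5]undec-8-en-1-one | O=C1CC[C@@H](Br)C(C)(C)[C@]12CCC(O[Si](CC)(CC)CC)=CC2 | intermediate
16 | (4R,6R,8S)-4,8-dibromo-5,5-dimethylspiro[5.5]undecane-1,9-dione | O=C1CC[C@@H](Br)C(C)(C)[C@]12CCC(=O)[C@@H](Br)C2 | intermediate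
17 | (4R,6R,8S,9R)-4,8-dibromo-9-hydroxy-5,5,9-trimethylspiro[5.5]undecan-1-one | O=C1CC[C@@H](Br)C(C)(C)[C@]12CC[C@@](C)(O)[C@@H](Br)C2 | intermediate
18 | bromonium ion from 17 (chloride salt; not isolated) | O=C1CC[C@@H](Br)C(C)(C)[C@]12CC[C@@]3(C)[Br+][C@H]3C2.[Cl-] | intermediate
19 | (4R,6R,8S,9S)-4,8-dibromo-9-chloro-5,5,9-trimethylspiro[5.5]undecan-1-one | O=C1CC[C@@H](Br)C(C)(C)[C@]12CC[C@](C)(Cl)[C@@H](Br)C2 | intermediate
20 | (2R,6S,8S,9S)-2,8-dibromo-9-chloro-1,1,9-trimethyl-5-methylidenespiro[5.5]undecane (CNP0211773.1) | C=C1CC[C@@H](Br)C(C)(C)[C@]12CC[C@](C)(Cl)[C@@H](Br)C2 | target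

Total step count: 12
Longest linear sequence: 12 steps (1 to 20)

Steps most likely to fail

Step 7. Bond formation at the crowded C7 may be slow, the formyl group may be lost by amine-induced retro-Claisen cleavage, or the two faces of C7 may not be told apart well enough. The fallback moves the conjugate addition to the ester stage. Setting out from 8, iron-catalysed Michael addition to 11 (FeCl3·6H2O cat., CH2Cl2, 23 °C) should give methyl (1R,3R)-3-bromo-2,2-dimethyl-6-oxo-1-(3-oxobutyl)cyclohexane-1-carboxylate F1 under neutral conditions where no formyl group is yet present. LiAlH4 (THF, 0 °C) would then reduce all three carbonyl groups to 4-bromo-2-(3-hydroxybutyl)-2-(hydroxymethyl)-3,3-dimethylcyclohexan-1-ol F2, and IBX (DMSO, 23 °C) would oxidise this triol to the keto aldehyde 12. Pyrrolidinium acetate alone then closes 12 to 14, where the route is rejoined.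

Step 11. After ionisation the C10 cation may lose a proton to give alkenes, or chloride may add before bromine has bridged, which would erode the trans relationship. The fallback adds both halogens to an alkene instead. Setting out from 15, CsF and PhNTf2 (DME, 23 °C) would give (4R,6R)-4-bromo-5,5-dimethyl-1-oxospiro[5.5]undec-8-en-9-yl trifluoromethanesulfonate F3. Negishi coupling with MeZnCl and Pd(PPh3)4 (THF, 40 °C) would give (4R,6R)-4-bromo-5,5,9-trimethylspiro[5.5]undec-8-en-1-one F4. Anti bromochlorination with Bu4NBrCl2 (CH2Cl2, −40 °C) should then give 19, bromine again adding to the face of C11 away from the axial C2 carbonyl and chloride to the tertiary C10. The route is rejoined at 19.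

Step 12. Carbonyl methylenation at the neopentyl C2 ketone may be slower than thermal decay of the titanium reagent. The fallback is a two-stage Peterson olefination setting out from 19. (Trimethylsilyl)methyllithium with CeCl3 (THF, −78 °C) should add to C2 to give 4,8-dibromo-9-chloro-5,5,9-trimethyl-1-[(trimethylsilyl)methyl]spiro[5.5]undecan-1-ol F5, and KH (THF, 0 °C) would trigger syn elimination of silanolate to give the target 20.

Further compounds
F1 | step 7 | methyl (1R,3R)-3-bromo-2,2-dimethyl-6-oxo-1-(3-oxobutyl)cyclohexane-1-carboxylate | O=C1CC[C@@H](Br)C(C)(C)[C@]1(C(=O)OC)CCC(C)=O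
F2 | step 7 | 4-bromo-2-(3-hydroxybutyl)-2-(hydroxymethyl)-3,3-dimethylcyclohexan-1-ol (carbinol epimers) | OC1CC[C@@H](Br)C(C)(C)[C@]1(CO)CCC(C)O
F3 | step 11 | (4R,6R)-4-bromo-5,5-dimethyl-1-oxospiro[5.5]undec-8-en-9-yl trifluoromethanesulfonate | O=C1CC[C@@H](Br)C(C)(C)[C@]12CCC(OS(=O)(=O)C(F)(F)F)=CC2
F4 | step 11 | (4R,6R)-4-bromo-5,5,9-trimethylspiro[5.5]undec-8-en-1-one | O=C1CC[C@@H](Br)C(C)(C)[C@]12CCC(C)=CC2
F5 | step 12 | 4,8-dibromo-9-chloro-5,5,9-trimethyl-1-[(trimethylsilyl)methyl]spiro[5.5]undecan-1-ol (C1 epimers) | C[Si](C)(C)CC1(O)CC[C@@H](Br)C(C)(C)[C@]12CC[C@](C)(Cl)[C@@H](Br)C2
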